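The easy step comes first: every step below has a single species on its left, so I keep the books per mole of substrate charged.

common to all: time 20 min

|  | substrate |
|---|---|
| Wednesday's | 0.040 M |
| Friday's | 0.080 M |
| Monday's | 0.15 M |
| Saturday's | 0.30 M |
| Tuesday's | 0.60 M |

    substrate → target (k1 = 0.046 min⁻¹)
    intermediate A → intermediate B (k2 = 0.079 min⁻¹)
    substrate ⇌ dormant form (K3 = 6.1, k3 = 0.042 min⁻¹)
    intermediate B ⇌ intermediate C (K4 = 2.0, k4 = 0.054 min⁻¹)
    substrate ⇌ intermediate A (K5 = 1.1, k5 = 0.095 min⁻¹)
    intermediate C → side product (k6 = 0.053 min⁻¹)

1. share of target in all that became target or side product for Wednesday's, Friday's, Monday's, Saturday's, Tuesday's, in this order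
2. how that number moves from the first to the last of them (hardly changes / rises, then falls / falls, then rises / falls all the way / rises all the way)

- "hardly changes" means that all values lie within two and a half points (for a concentration: within two and a half percent of the largest)
- run time (Wednesday's): 20 min

**The entries.** Substrate leaves for target with 0.046 min⁻¹, for dormant form with 0.042 min⁻¹ and for intermediate A with 0.095 min⁻¹. Dormant form has one way out, back into substrate, so I enter it as a deferral and not as an exit. Intermediate A returns to substrate with 0.0864 min⁻¹ or goes on to intermediate B with 0.079 min⁻¹, so 47.8% of what enters it passes on. Intermediate B and intermediate C trade with each other, and their one exit is side product.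

**Closing the books.** Intermediate A starts empty and ends empty, so over the whole life of a flask its inflow and outflow balance. Substrate therefore feeds the road to side product with a net constant of 0.0454 min⁻¹, against 0.046 min⁻¹ towards target. The share of target among the two exits, which I call the final split 50.3%, is the selectivity at the end of the books. No charge enters it.

**The asked time.** The question stands at 20 min, and the road to side product has 3 steps in line. Their forward half-lives add up to 34.7 min, longer than the run. So I commit to a flat row, since amounts scale with the charge, and to a share well above the final split. My reckoning gives no figure for the row itself and stops there.

**The forecast.** It gave 92.8% at 0.040 M and 92.8% at 0.60 M, shape hardly changes, on the ground that “all concentrations scale with the starting substrate”. My final split is a different number, for a different time.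

**The result.** The simulation gives 91.9%, 91.9%, 91.9%, 91.9% and 91.9%, and the shape is hardly changes.

**Time allowed.** Wednesday's share describes an unfinished flask: at 20.0 min it holds 30.2% target and 2.67% side product, with 15.9% intermediate B and 6.37% intermediate C still on the road. The largest single effect is the time allowed: with the limit of 20 min taken away and a tenfold time in its place, Wednesday's share falls to 51.7%, just above the final split. Tuesday's, with its larger charge, has the same final split of 50.3%, and with the limit of 20 min taken away and a tenfold time in its place, its share reads 51.7%.

The constants used here are invented; the rest is arithmetic.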